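4 questions stand on this flask, and 2 times read from Sunday's run serve them.

| setting | Sunday's | Wednesday's | flask |
|---|---|---|---|
| Ja | 0.20 M | 0.20 M | 0.20 M |
| Jb | 0.20 M | 0.20 M | 0.200 M |
| temperature | 35 °C | 20 °C | 35 °C |
| remark | the very flask that is asked about, followed so far | run made earlier |  |
| time |  |  | 3.0 d |

| run | time / h | Jc / % |
|---|---|---|
| Sunday's | 12.0 | 31.3 |
| Sunday's | 25.0 | 40.3 |
| Sunday's | 30.0 | 42.0 |
| Sunday's | 50.0 | 41.6 |
| Sunday's | 60.0 | 40.0 |
| Wednesday's | 25.0 | 12.0 |
| Wednesday's | 48.0 | 17.5 |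
| Wednesday's | 60.0 | 20.5 |
| Wednesday's | 96.0 | 23.9 |
| Wednesday's | 120 | 25.4 |

(scatter of a reading: 1 percentage point)

- birch: at 3.0 d take out 90% of the Jc then present, then wait 40 h
- larch: change nothing and wait 40 h more
- maple: at 3.0 d add Ja, 50.0% of the amount charged, then wait 40 h
- alder: at 3.0 d raise the temperature by 20 K, then wait 40 h

- in percentages every species weighs as the Ja in it: one Jf counts as two
- what is taken out of Jc is counted as made
- steps that have been proposed: Ja <-> Jb; Ja -> Jc; Jb -> Jd; Jc <-> Jd; Jc <-> Je; 2 Jb -> Jf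
- additions bring no volume worth counting

- Jc, in percent of the Ja and Jb together first charged, at 3.0 d
- which option adds most Jc ("none" when 2 percentage points or less is all one gets) (birch / larch / maple / alder / none)
- Jc present, with what was taken out counted in, in percent of the Ja and Jb together first charged, after birch
- Jc present, with what was taken out counted in, in percent of the Ja and Jb together first charged, after larch

Sunday's run is this very flask. Its first reading gives the early pace of [Jc], and at that pace the read peak of 42.0% takes a making time of 16.1 h. Between 30.0 h and 60.0 h [Jc] drops 2 percentage points, a small step against a scatter of 1 point. At that late pace the peak lasts a fall time of 630 h. I divide one by the other, so time drops out, and get 39.1. I call this the hold ratio, fall time over making time.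

As a rough estimate, I carry the late pace straight on. That gives me 39.2% at 3.0 d. Larch then costs 2.7 points, which leaves 36.5%. I put no number on the other options.

The forecast says 38.5% now, 34% after larch, 42% after birch, and maple as best. Of alder it says “so 20 K more mainly accelerates the loss of Jc”.

The flask gives 39.7%, 37.6% after larch and 54.9% after birch. The best option is alder, with 19 points against 11 points for maple.

    Ja ⇌ Jb (K = 0.0550, k = 0.0130 h⁻¹, Ea = 107 kJ mol⁻¹, ΔH = −8.00 kJ mol⁻¹)
    Ja → Jc (k = 0.0740 h⁻¹, Ea = 100 kJ mol⁻¹)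
    Jb → Jd (k = 0.0740 h⁻¹, Ea = 91.0 kJ mol⁻¹)
    Jc ⇌ Jd (K = 0.440, k = 0.120 h⁻¹, Ea = 89.0 kJ mol⁻¹, ΔH = −39.0 kJ mol⁻¹)
    Jc ⇌ Je (K = 0.790, k = 0.0160 h⁻¹, Ea = 109 kJ mol⁻¹, ΔH = −54.0 kJ mol⁻¹)
    2 Jb → Jf (k = 0.920 L mol⁻¹ h⁻¹, Ea = 55.0 kJ mol⁻¹)
    (constants at 35 °C)

The wait costs 2.1 points, so this flask's fall time is 735 h and its hold ratio 45.7. Ja → Jc ran while [Ja] fell from 43.0% at 7.20 h to 5.23% at 36.0 h, and [Jc] reached 42.8%. Then Jc → Je ran on, with [Ja] at 0.363%, while [Je] rose from 14.5% to 23.8% by 72.0 h. If the neighbour flask with 0.80 M of Ja kept the read peak and my hold ratio of 39.1, it would stand at 39.2% at 3.0 d, but it stands at 44.2%, with [Jf] at 9.13% against 18.4% in this flask.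

The runs stem from a simulated flask for an exercise; scatter was added.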